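(The numbers in the tables are simulated with constants of no real substance.)

Percent of the two substrates charged together is the unit of every reading here, and each reading is good to 2 percentage points.

all flasks: left-handed substrate 0.020 M; right-handed substrate 0.020 M

| run | coupling partner | precatalyst | remark | time |
|---|---|---|---|---|
| winter | 2.2 equiv (fed, over 6.0 min) | 5 mol% | the very flask that is asked about, followed so far |  |
| summer | 2.2 equiv (fed, over 6.0 min) | 2.5 mol% | run made earlier |  |
| flask | 2.20 equiv (fed, over 6.0 min) | 5 mol% |  | 20 min |

- winter (time / s: left-handed product / %, right-handed product / %): 10.0: 1, 0; 20.0: 0, 0; 40.0: 1, 2; 90.0: 0, 0
- summer (time / min: left-handed product / %, right-handed product / %): 0.667: 4, 0; 1.33: 0, 3; 3.00: 2, 3; 8.00: 19, 9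

(scatter of a reading: 2 percentage points)

- catalyst is single-handed; left-handed substrate and right-handed substrate are mirror images of each other, charged as a racemate, each of them at the stated concentration
- steps thought possible: coupling partner + catalyst + left-handed substrate -> catalyst + left-handed product; coupling partner + catalyst + right-handed substrate -> catalyst + right-handed product; left-handed substrate <-> right-handed substrate; coupling partner -> decomposition product; 2 catalyst <-> resting dimer; coupling partner + precatalyst -> catalyst + spent reagent
- an excess is the difference of the two amounts in percent of their sum
- an excess is below zero if the other one leads

- left-handed product and right-handed product together, in percent of the left-handed substrate and right-handed substrate charged together, at 20 min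
- excess of left-handed product over right-handed product in the product at 20 min
- whether the exchange between left-handed substrate and right-handed substrate keeps pace with the reaction: how far the product's excess at 20 min gets from its value without exchange to its value with instant exchange (above 80% keeps pace, below 20% hardly takes part, else lags behind)

1. The flask asked about is the winter run. Its readings up to 90.0 s stay at or below 2%, so they show no handedness.

2. The summer run looks nearly the same, with half the precatalyst. At 8.00 min it reads 19% left-handed and 9% right-handed product, so r reads 2.11, with the scatter of those two readings. I call r the split: left-handed product over right-handed product.

3. Both product steps use the same catalyst and coupling partner, so these cancel in the ratio of the two rates. That ratio holds the rate constants and the substrate ratio. The precatalyst loading therefore changes how fast each flask runs, not the split at a given substrate ratio.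

4. First round: with instant exchange the substrates stay level and r stays put as the selectivity factor s, the ratio of the two rate constants. The summer reading then gives an excess of 35.7%.

5. Second round: I put that reading back in without exchange. On that assumption my estimate for the summer run is 62.0% of its left-handed substrate and 82.0% of its right-handed substrate left at that reading, and the ratio of their logarithms gives an estimate s = 2.41. Without exchange, r then sinks towards one as a racemate runs down.

6. The readings are of the products, and the one summer split fits either round. My bet is that r holds in the winter flask, which puts its excess near 35.7%.

7. The forecast gives 74% (52% to 93%), an excess of 29% (13% to 46%), lower than my figure, and says the exchange lags behind: “The data cannot distinguish these, so I guess an intermediate value”.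

    coupling partner + catalyst + left-handed substrate → catalyst + left-handed product (k = 538 /M²/s)
    coupling partner + catalyst + right-handed substrate → catalyst + right-handed product (k = 186 /M²/s)
    left-handed substrate ⇌ right-handed substrate (k = 0.0106 /s)
    coupling partner → decomposition product (k = 1.41 × 10⁻⁵ /s)
    2 catalyst ⇌ resting dimer, settled at all times (K = 29200 /M)
    coupling partner + precatalyst → catalyst + spent reagent (k = 4.16 /M/s)

The winter flask gives 66.7% with an excess of 46.8%, which is 18 points above the forecast, and the exchange keeps pace, 91% of the way to instant exchange. At 20.0 min the right-handed substrate leads the left-handed by 1.67% among what is left. In this flask r is 2.80 at 5.00 min, with 17.5% reacted, and 2.76 at 20.0 min. The neighbour flask with 0.550 equiv of coupling partner stands at 19.5% at 20.0 min, and its r is 2.86.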